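**Strategy.** The 3-(hydroxymethyl)-5-ylidene-furan-2(5H)-one ring is dissected at its two ring C–C single bonds, C4–C5 and C2–C3. The C3=C4 unit (H on C4, CH2OH on C3) is then a terminal propargylic alkyne, C5 with its exocyclic CH is an acyl group with its α-CH2, and C2 is carbon monoxide. One cobalt-carbonyl-mediated operation joins acid chloride, alkyne and CO, closes the lactone at O1–C2 and eliminates to the ylidene butenolide. The precursor is the open-chain (S)-3-methyl acid chloride carrying the whole furanoterpenoid chain; its stereocentre comes from (S)-β-butyrolactone by copper-catalysed SN2 opening with inversion.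

Key step: step 9

Remark: NaCo(CO)4 is used as a stock ether solution prepared beforehand from Co2(CO)8; all other reagents are used as purchased.

Step 1
Reactants: 1 furan-3-ylmethanol
Product: 2 3-(chloromethyl)furan
Conditions: PPh3, hexachloroacetone, CH2Cl2, 0 °C
Reagents that add atoms: hexachloroacetone, ClC(Cl)(Cl)C(=O)C(Cl)(Cl)Cl
Why: Appel-type deoxychlorination, in which the alkoxyphosphonium ion is displaced by chloride (SN2) under neutral conditions that spare the acid-sensitive furan.

Step 2
Reactants: 2 3-(chloromethyl)furan, 3 geranyl chloride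
Product: 5 dendrolasin, via (furan-3-ylmethyl)magnesium chloride 4 (not isolated)
Conditions: Mg turnings, THF, 0 °C; then 3, Li2CuCl4 (3 mol%), THF, 0 to 20 °C
Reagents that add atoms: none
Why: Copper-catalysed sp3–sp3 Grignard cross-coupling (Kochi type), in which the furylmethyl Grignard reagent should substitute the primary allylic chloride at its α-carbon so that the E olefin of 3 is carried over unchanged.

Step 3
Reactants: 5 dendrolasin
Product: 6 (2E,6E)-9-(furan-3-yl)-2,6-dimethylnona-2,6-dien-1-ol
Conditions: SeO2 (0.3 equiv), t-BuOOH (2 equiv), salicylic acid (0.1 equiv), CH2Cl2, 0 to 20 °C, stopped at partial conversion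
Reagents that add atoms: selenium dioxide, O=[Se]=O; tert-butyl hydroperoxide, CC(C)(C)OO
Why: Riley allylic oxidation (ene reaction, then [2,3]-sigmatropic shift) should attack the terminal trisubstituted olefin at its (E)-methyl group and so give the (E)-allylic alcohol, the furan being left alone under the catalytic, buffered conditions.

Step 4
Reactants: 6 (2E,6E)-9-(furan-3-yl)-2,6-dimethylnona-2,6-dien-1-ol
Product: 7 3-[(3E,7E)-9-chloro-4,8-dimethylnona-3,7-dien-1-yl]furan
Conditions: PPh3, hexachloroacetone, CH2Cl2, 0 °C
Reagents that add atoms: hexachloroacetone, ClC(Cl)(Cl)C(=O)C(Cl)(Cl)Cl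
Why: Appel-type chlorination by SN2 at the primary allylic carbon, without allylic transposition, so the olefin geometry is kept.

Step 5
Reactants: 7 3-[(3E,7E)-9-chloro-4,8-dimethylnona-3,7-dien-1-yl]furan
Product: 8 3-[(3E,7E)-4,8-dimethylundeca-3,7,10-trien-1-yl]furan
Conditions: vinylmagnesium bromide (1.5 equiv), Li2CuCl4 (5 mol%), THF, −30 to 0 °C
Reagents that add atoms: vinylmagnesium bromide, C=C[Mg]Br
Why: Copper-catalysed substitution of the primary allylic chloride by the vinyl Grignard reagent at the α-carbon should give the skipped diene, γ-attack being disfavoured at the substituted olefin carbon.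

Step 6
Reactants: 8 3-[(3E,7E)-4,8-dimethylundeca-3,7,10-trien-1-yl]furan
Product: 10 3-[(3E,7E)-11-chloro-4,8-dimethylundeca-3,7-dien-1-yl]furan, via alkylzirconocene chloride 9 (not isolated)
Conditions: Cp2Zr(H)Cl (1.2 equiv), THF, 20 °C; then N-chlorosuccinimide (1.1 equiv), 0 °C
Reagents that add atoms: N-chlorosuccinimide, ClN1C(=O)CCC1=O
Why: Hydrozirconation is selective for the monosubstituted alkene and places zirconium on the terminal carbon, and the C–Zr bond is then cleaved by the N-chloro imide to the primary chloride while the trisubstituted olefins stay untouched.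

Step 7
Reactants: 10 3-[(3E,7E)-11-chloro-4,8-dimethylundeca-3,7-dien-1-yl]furan, 11 (S)-β-butyrolactone
Product: 13 (3S,7E,11E)-14-(furan-3-yl)-3,7,11-trimethyltetradeca-7,11-dienoic acid, via alkylmagnesium chloride 12 (not isolated)
Conditions: Mg turnings, THF, 60 °C; then CuBr·SMe2 (5 mol%), 11, THF/Me2S, −30 to 0 °C; then cold 1 M HCl
Reagents that add atoms: none
Why: Copper-catalysed SN2 opening of the β-lactone at its β-carbon (alkyl–oxygen cleavage) by the Grignard reagent proceeds with inversion and turns (S)-11 into the (S)-3-methyl acid (the descriptor is unchanged because the CIP ranks of the leaving and entering groups differ), which is the configuration of the target.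

Step 8
Reactants: 13 (3S,7E,11E)-14-(furan-3-yl)-3,7,11-trimethyltetradeca-7,11-dienoic acid
Product: 14 (3S,7E,11E)-14-(furan-3-yl)-3,7,11-trimethyltetradeca-7,11-dienoyl chloride
Conditions: 1-chloro-N,N,2-trimethylprop-1-en-1-amine (1.2 equiv), CH2Cl2, 0 to 20 °C; concentrated and used crude
Reagents that add atoms: 1-chloro-N,N,2-trimethylprop-1-en-1-amine, CC(C)=C(Cl)N(C)C
Why: Acid chloride formation with the α-chloroenamine releases no HCl, so the furan and the trisubstituted olefins should survive, and the β-stereocentre cannot enolise.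

Step 9
Reactants: 14 (3S,7E,11E)-14-(furan-3-yl)-3,7,11-trimethyltetradeca-7,11-dienoyl chloride, 15 tert-butyldimethyl(prop-2-yn-1-yloxy)silane
Product: 18 (5Z)-3-{[(tert-butyldimethylsilyl)oxy]methyl}-5-[(2S,6E,10E)-13-(furan-3-yl)-2,6,10-trimethyltrideca-6,10-dien-1-ylidene]furan-2(5H)-one, via acylcobalt tetracarbonyl 16 (not isolated), via lactonyl cobalt tricarbonyl 17 (not isolated)
Conditions: NaCo(CO)4 (1.05 equiv), Et2O, CO (1 atm), 0 °C; then 15 (1.5 equiv), 0 to 25 °C; then N-ethyldicyclohexylamine (1.2 equiv), 25 °C
Reagents that add atoms: sodium tetracarbonylcobaltate NaCo(CO)4, [Na+].[Co-](=C=O)(=C=O)(=C=O)=C=O; carbon monoxide, [C-]#[O+]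
Why: Co(CO)4− displaces chloride from 14 to give 16; after loss of CO and coordination of 15, syn-acylcobaltation places the acyl carbon on the free alkyne terminus (new C5–C4 bond of the furanone) and cobalt on the carbon bearing CH2OSi, where CO insertion forms the C3–C2 bond. The ketone oxygen then attacks the new acylcobalt carbon (5-exo-trig O-acylation, so the ring closes at O1–C2) to give the η3-lactonyl complex 17, and the hindered amine removes a proton from the CH2 next to C5 as the cobalt departs and is recaptured by CO as Co(CO)4−. This is the known acylcobalt tetracarbonyl–alkyne–CO annulation to 2,4-pentadieno-4-lactones, run here with a full equivalent of cobalt so that no acid chloride meets the amine. No new stereocentre is formed; the exocyclic olefin should settle as the Z isomer (alkyl syn to the ring oxygen) because the E isomer suffers allylic strain against H-4, and the neighbouring stereocentre is untouched since only the adjacent CH2 loses a proton. The step needs regiocontrol in the alkyne insertion, which the steric difference between the free terminus and the CH2OSi-bearing carbon should secure, and elimination towards the side chain, which the oxocarbenium-like C5 terminus of the allyl unit should secure.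

Step 10
Reactants: 18 the silyl ether from step 9
Product: 19 (5Z)-5-[(2S,6E,10E)-13-(furan-3-yl)-2,6,10-trimethyltrideca-6,10-dien-1-ylidene]-3-(hydroxymethyl)furan-2(5H)-one
Conditions: HF·pyridine, pyridine, THF, 0 to 20 °C
Reagents that add atoms: none
Why: Fluoride-mediated cleavage of the primary silyl ether under buffered, weakly acidic conditions should avoid base-induced isomerisation of the ylidene butenolide and epimerisation of the allylic stereocentre.

**Compound list**

1 | furan-3-ylmethanol | OCc1ccoc1 | starting material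
2 | 3-(chloromethyl)furan | ClCc1ccoc1 | intermediate
3 | geranyl chloride [(2E)-1-chloro-3,7-dimethylocta-2,6-diene] | ClC/C=C(\C)CCC=C(C)C | starting material
4 | (furan-3-ylmethyl)magnesium chloride | Cl[Mg]Cc1ccoc1 | intermediate
5 | dendrolasin [3-[(3E)-4,8-dimethylnona-3,7-dien-1-yl]furan] | C/C(=C\CCc1ccoc1)CCC=C(C)C | intermediate
6 | (2E,6E)-9-(furan-3-yl)-2,6-dimethylnona-2,6-dien-1-ol | C/C(=C\CCc1ccoc1)CC/C=C(\C)CO | intermediate
7 | 3-[(3E,7E)-9-chloro-4,8-dimethylnona-3,7-dien-1-yl]furan | C/C(=C\CCc1ccoc1)CC/C=C(\C)CCl | intermediate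
8 | 3-[(3E,7E)-4,8-dimethylundeca-3,7,10-trien-1-yl]furan | C/C(=C\CCc1ccoc1)CC/C=C(\C)CC=C | intermediate
9 | chlorobis(cyclopentadienyl)[(4E,8E)-11-(furan-3-yl)-4,8-dimethylundeca-4,8-dien-1-yl]zirconium (cyclopentadienyl rings drawn σ-bonded) | C/C(=C\CCc1ccoc1)CC/C=C(\C)CCC[Zr](Cl)(C1C=CC=C1)C1C=CC=C1 | intermediate
10 | 3-[(3E,7E)-11-chloro-4,8-dimethylundeca-3,7-dien-1-yl]furan | C/C(=C\CCc1ccoc1)CC/C=C(\C)CCCCl | intermediate
11 | (S)-β-butyrolactone [(4S)-4-methyloxetan-2-one] | C[C@H]1CC(=O)O1 | starting material
12 | [(4E,8E)-11-(furan-3-yl)-4,8-dimethylundeca-4,8-dien-1-yl]magnesium chloride | C/C(=C\CCc1ccoc1)CC/C=C(\C)CCC[Mg]Cl | intermediate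
13 | (3S,7E,11E)-14-(furan-3-yl)-3,7,11-trimethyltetradeca-7,11-dienoic acid | C/C(=C\CCc1ccoc1)CC/C=C(\C)CCC[C@H](C)CC(=O)O | intermediate
14 | (3S,7E,11E)-14-(furan-3-yl)-3,7,11-trimethyltetradeca-7,11-dienoyl chloride | C/C(=C\CCc1ccoc1)CC/C=C(\C)CCC[C@H](C)CC(=O)Cl | intermediate
15 | tert-butyldimethyl(prop-2-yn-1-yloxy)silane | C#CCO[Si](C)(C)C(C)(C)C | starting material
16 | tetracarbonyl[(3S,7E,11E)-14-(furan-3-yl)-3,7,11-trimethyltetradeca-7,11-dienoyl]cobalt | C/C(=C\CCc1ccoc1)CC/C=C(\C)CCC[C@H](C)CC(=O)[Co](=C=O)(=C=O)(=C=O)=C=O | intermediate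
17 | tricarbonyl(η3-lactonyl)cobalt complex of the 5-alkyl-3-(silyloxymethyl)-2-oxo-2,5-dihydrofuranyl unit (drawn as the σ-form bonded at C5; C5 configuration not defined) | C/C(=C\CCc1ccoc1)CC/C=C(\C)CCC[C@H](C)CC1([Co](=C=O)(=C=O)=C=O)C=C(CO[Si](C)(C)C(C)(C)C)C(=O)O1 | intermediate
18 | (5Z)-3-{[(tert-butyldimethylsilyl)oxy]methyl}-5-[(2S,6E,10E)-13-(furan-3-yl)-2,6,10-trimethyltrideca-6,10-dien-1-ylidene]furan-2(5H)-one | C/C(=C\CCc1ccoc1)CC/C=C(\C)CCC[C@H](C)/C=C1/C=C(CO[Si](C)(C)C(C)(C)C)C(=O)O1 | intermediate
19 | (5Z)-5-[(2S,6E,10E)-13-(furan-3-yl)-2,6,10-trimethyltrideca-6,10-dien-1-ylidene]-3-(hydroxymethyl)furan-2(5H)-one | C/C(=C\CCc1ccoc1)CC/C=C(\C)CCC[C@H](C)/C=C1/C=C(CO)C(=O)O1 | target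

Total step count: 10. Longest linear sequence: 10 steps (1 to 19).

**Steps most likely to fail**

Step 9 (key step). What may go wrong: insertion of the alkyne into the acyl–cobalt bond with the reverse regiochemistry, loss of the proton from the CH2OSi side instead of the side chain when the lactonyl complex collapses, or incomplete Z control at the exocyclic olefin. Precedent for this annulation covers simple alkynes and simple acyl groups only. Fallback: the same two fragments are joined in two separate, known metal-catalysed events. Setting out from 14 and 15, addition of the acid chloride across the terminal alkyne with [IrCl(cod)]2 and dicyclohexyl(2',6'-diisopropoxybiphenyl-2-yl)phosphine in toluene at 90 °C should give the (Z)-β-chloroenone F1, with the acyl group on the alkyne terminus and chlorine on the substituted carbon. Carbonylation of F1 with PdCl2(PPh3)2, CO and NEt3 in MeCN at 80 °C, in which the acylpalladium is trapped by the enol oxygen of the ketone, should then close the ring and return the route at 18.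

Step 3. What may go wrong: competing oxidation at the internal olefin or on the furan ring, and over-oxidation to the enal, so that little of 5 is converted cleanly. Fallback: the oxidation is done before the furan is present. Commercial geranyl acetate is oxidised with SeO2 and t-BuOOH to (2E,6E)-8-hydroxy-3,7-dimethylocta-2,6-dien-1-yl acetate F2, the allylic acetate deactivating the neighbouring olefin. F2 is then treated with an excess of Grignard reagent 4 (made from 2) and Li2CuCl4 in THF at −10 °C; the first equivalent forms the alkoxide and the next displaces the allylic acetate at the α-carbon, which returns the route at 6.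

Step 6. What may go wrong: electrophilic chlorination of the furan or the trisubstituted olefins by the N-chloro imide, or zirconium hydride chain-walking that moves the skipped diene into conjugation. Fallback: boron replaces zirconium and the halide is made by an Appel reaction. Setting out from 8, 9-BBN in THF should give the B-alkyl-9-borabicyclo[3.3.1]nonane F3, which NaBO3·4H2O oxidises to the primary alcohol F4. CBr4 and PPh3 convert F4 into the primary bromide F5. Mg in THF then gives the alkylmagnesium bromide F6, which opens lactone 11 under CuBr·SMe2 catalysis as in step 7 and returns the route at 13.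

**Further compounds**

F1 | step 9 | (2Z,6S,10E,14E)-1-[(tert-butyldimethylsilyl)oxy]-2-chloro-17-(furan-3-yl)-6,10,14-trimethylheptadeca-2,10,14-trien-4-one | C/C(=C\CCc1ccoc1)CC/C=C(\C)CCC[C@H](C)CC(=O)/C=C(\Cl)CO[Si](C)(C)C(C)(C)C
F2 | step 3 | (2E,6E)-8-hydroxy-3,7-dimethylocta-2,6-dien-1-yl acetate | CC(=O)OC/C=C(\C)CC/C=C(\C)CO
F3 | step 6 | 9-[(4E,8E)-11-(furan-3-yl)-4,8-dimethylundeca-4,8-dien-1-yl]-9-borabicyclo[3.3.1]nonane | C/C(=C\CCc1ccoc1)CC/C=C(\C)CCCB1C2CCCC1CCC2
F4 | step 6 | (4E,8E)-11-(furan-3-yl)-4,8-dimethylundeca-4,8-dien-1-ol | C/C(=C\CCc1ccoc1)CC/C=C(\C)CCCO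
F5 | step 6 | 3-[(3E,7E)-11-bromo-4,8-dimethylundeca-3,7-dien-1-yl]furan | C/C(=C\CCc1ccoc1)CC/C=C(\C)CCCBr
F6 | step 6 | [(4E,8E)-11-(furan-3-yl)-4,8-dimethylundeca-4,8-dien-1-yl]magnesium bromide | C/C(=C\CCc1ccoc1)CC/C=C(\C)CCC[Mg]Br
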